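At early times the ochre flask shows intermediate C climbing fast and target barely begun, so the decision for the next run is when to stop it and whether to change the charge.

| setting | ochre | grey | flask |
|---|---|---|---|
| starting material | 0.30 M | 0.45 M | 0.30 M |
| remark | the very flask that is asked about, followed so far | run made earlier |  |
| time |  |  | 15 min |

| run | time / min | intermediate C / % | target / % |
|---|---|---|---|
| ochre | 1.33 | 27.6 | 3.7 |
| ochre | 2.00 | 36.1 | 8.1 |
| ochre | 3.00 | 44.2 | 14.7 |
| ochre | 5.00 | 48.7 | 27.8 |
| grey | 1.33 | 26.1 | 3.6 |
| grey | 2.50 | 40.6 | 11.3 |
| grey | 4.00 | 47.6 | 21.6 |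
| grey | 6.00 | 48.3 | 33.5 |

(each reading ± 0.3 percentage points)

* time, not beyond 15 min, at which the flask holds most intermediate C
* the amount of intermediate C, in percent of the starting material charged, at that time

- a reading or a percentage of target counts all its forms, free or not

Let R be the part of the charge in neither intermediate C nor target. In the ochre run R falls from 68.7 % at 1.33 min to 23.5 % at 5.00 min. I freeze its fractional loss per minute as the remainder constant k, 0.292 min⁻¹, and take kR as the feed of intermediate C. At 5.00 min that feed is 0.0687 min⁻¹ of the charge.

Target gains 0.0595 min⁻¹ of the charge across 4.00 min to 6.00 min in the grey run, and I freeze this as the drain v of intermediate C. The feed is larger, so on this reckoning intermediate C is still rising in the ochre run at 5.00 min. Setting kR equal to v puts my peak at 5.49 min, at 48.9 %. That is 0.23 percentage points above the ochre reading at 5.00 min, less than the scatter of 0.3 points. The grey run, with its larger charge, reads 48.3 % at 6.00 min, which is below my peak height, so I keep 0.30 M and stop near my peak time.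

The forecast gives 5.5 min (from 4.8 min to 6.5 min) and 49 % (from 48.5 % to 49.8 %), noting: “By 6 min, loss slightly exceeds formation.”

The flask reaches 48.9 % at 5.55 min.

    intermediate B → target (k = 0.0750 min⁻¹)
    intermediate C ⇌ target (K = 1.30, k = 0.210 min⁻¹)
    starting material → intermediate B (k = 0.100 min⁻¹)
    crystals ⇌ target, rate k4*(cs4 - [target]) while solid is left; crystals form when [target] > cs4 (solubility = 0.260 M, k = 2.10 min⁻¹)
    starting material → intermediate A (k = 6.60 min⁻¹)
    intermediate A → intermediate C (k = 0.320 min⁻¹)
    intermediate B ⇌ intermediate A (K = 2.30, k = 0.0380 min⁻¹)

At 5.55 min in this flask, intermediate A feeds intermediate C at 0.0523 min⁻¹ of the charge, while intermediate C loses a net 0.0523 min⁻¹ of the charge to target. Run back from the ochre 5.00 min value, k gives an R of 31.5 % at 4.00 min, and the flask read at that time holds 31.0 % as intermediate A and intermediate B together.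

All runs are simulated with constants of no real substance.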